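**Retrosynthetic overview**

1. The target is traced back by one desilylation to its 4'-O-TIPS ether. Rings A and B are bought as arenes; ring C is the only ring made, and it is made last.
2. Ring C is opened at C3–C4. The flavanone is the hydroacylation isomer of an achiral salicylaldehyde carrying an aryl 1-arylvinyl ether (O1–C2(ring B)=C3H2) ortho to the formyl group. A rhodium-catalysed enantioselective intramolecular hydroacylation closes ring C and sets C2 in one operation.
3. Enabling feature: C2, the only stereocentre, is a benzylic ring C carbon bonded to O1 and ring B, next to the unsubstituted C3 methylene, so C2=C3 can be an enol ether. C4 sits on C4a of ring A between O1 (on C8a) and the free C5 hydroxyl, so the cut leaves a salicylaldehyde whose phenoxide can hold rhodium at the acyl carbon.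
4. The enol ether comes from E2 dehydrobromination of a β-bromo benzylic ether. That ether is made by Mitsunobu union of the ring A aldehyde (at its less hindered hydroxyl) with a ring B bromohydrin.
5. Ring A aldehyde: 2,4,6-trihydroxybenzaldehyde, 4-O-methylation, then C-prenylation. Ring B: 2-bromo-4'-hydroxyacetophenone, silylation, then reduction.

Key step: step 7

Remark: the enantiomer of DTBM-SEGPHOS that delivers (2S) is used in step 7.

**Route**

Step 1
Reactants: 1 2,4,6-trihydroxybenzaldehyde
Product: 2 2,6-dihydroxy-4-methoxybenzaldehyde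
Conditions: Me2SO4 (1.0 equiv), K2CO3 (1.0 equiv), acetone, rt
Reagents that add atoms: dimethyl sulfate, COS(=O)(=O)OC
Why: Williamson O-methylation, in which the 4-hydroxyl (para to the formyl group and not hydrogen-bonded to it) is the most acidic phenol of 1 and should be methylated by one equivalent of base and electrophile in preference to the two ortho hydroxyls.

Step 2
Reactants: 2 2,6-dihydroxy-4-methoxybenzaldehyde; 3 prenyl bromide
Product: 4 2,6-dihydroxy-4-methoxy-3-(3-methylbut-2-en-1-yl)benzaldehyde
Conditions: 10% aq. KOH, 0 °C to rt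
Reagents that add atoms: none
Why: Phenoxide C-alkylation (C-prenylation of an acylphloroglucinol-type nucleus in aqueous alkali), in which C3 of the symmetric dianion is ortho to one phenoxide and para to the other, water solvation of the oxygens steers the allylic bromide to carbon, and the equivalence of C3 and C5 means monoalkylation gives a single regioisomer.

Step 3
Reactants: 5 2-bromo-1-(4-hydroxyphenyl)ethan-1-one
Product: 6 2-bromo-1-{4-[tri(propan-2-yl)silyloxy]phenyl}ethan-1-one
Conditions: TIPSOTf, 2,6-lutidine, CH2Cl2, −78 to 0 °C
Reagents that add atoms: triisopropylsilyl trifluoromethanesulfonate, CC(C)[Si](C(C)C)(C(C)C)OS(=O)(=O)C(F)(F)F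
Why: Silyl ether formation, in which the phenol is silylated by the silyl triflate and a hindered, non-nucleophilic base at low temperature so that the α-bromo ketone is left untouched.

Step 4
Reactants: 6 2-bromo-1-{4-[tri(propan-2-yl)silyloxy]phenyl}ethan-1-one
Product: 7 rac-2-bromo-1-{4-[tri(propan-2-yl)silyloxy]phenyl}ethan-1-ol
Conditions: NaBH4, MeOH/THF, 0 °C; aq. NH4Cl quench
Reagents that add atoms: none
Why: Borohydride reduction of the ketone should give the racemic bromohydrin without epoxide closure under cold, neutral-quench conditions, and the configuration of this carbon is irrelevant because it becomes sp2 in step 6.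

Step 5
Reactants: 4 2,6-dihydroxy-4-methoxy-3-(3-methylbut-2-en-1-yl)benzaldehyde; 7 rac-2-bromo-1-{4-[tri(propan-2-yl)silyloxy]phenyl}ethan-1-ol
Product: 8 rac-6-(2-bromo-1-{4-[tri(propan-2-yl)silyloxy]phenyl}ethoxy)-2-hydroxy-4-methoxy-3-(3-methylbut-2-en-1-yl)benzaldehyde
Conditions: PPh3, DIAD, THF, 0 °C to rt
Reagents that add atoms: none
Why: Mitsunobu etherification, in which the acidic salicylaldehyde-type phenol serves as pronucleophile, the hydroxyl flanked by an aromatic hydrogen should react in preference to the one buttressed by the prenyl group, and the remaining hydroxyl stays chelated to the formyl group so that monoalkylation at the future O1 is expected.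

Step 6
Reactants: 8 rac-6-(2-bromo-1-{4-[tri(propan-2-yl)silyloxy]phenyl}ethoxy)-2-hydroxy-4-methoxy-3-(3-methylbut-2-en-1-yl)benzaldehyde
Product: 9 2-hydroxy-4-methoxy-3-(3-methylbut-2-en-1-yl)-6-[(1-{4-[tri(propan-2-yl)silyloxy]phenyl}ethenyl)oxy]benzaldehyde
Conditions: KOtBu (2.5 equiv), THF, 0 °C; pH 7 buffer work-up, chromatography on Et3N-deactivated silica
Reagents that add atoms: none
Why: E2 dehydrobromination, in which tert-butoxide removes the only β-hydrogen (benzylic and α to oxygen) to give the achiral 1-arylvinyl aryl ether, while the phenoxide formed from the free hydroxyl is a spectator and the non-enolizable aldehyde and the aryl TIPS ether should tolerate the cold base.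

Step 7
Reactants: 9 2-hydroxy-4-methoxy-3-(3-methylbut-2-en-1-yl)-6-[(1-{4-[tri(propan-2-yl)silyloxy]phenyl}ethenyl)oxy]benzaldehyde
Product: 10 (2S)-5-hydroxy-7-methoxy-6-(3-methylbut-2-en-1-yl)-2-{4-[tri(propan-2-yl)silyloxy]phenyl}-2,3-dihydro-4H-chromen-4-one
Conditions: [Rh(cod)Cl]2 (2.5 mol %), DTBM-SEGPHOS (5.5 mol %; ligand enantiomer chosen for 2S), K3PO4 (10 mol %), 1,4-dioxane, 60 °C
Reagents that add atoms: none
Why: Proposed new method: deprotonation of the C5 hydroxyl lets the phenoxide bind monovalent rhodium, chelate-assisted oxidative addition of the formyl C–H gives a trivalent acyl rhodium hydride held in a five-membered O,C-chelate that resists decarbonylation, the hydride migrates to the aryl- and oxygen-bearing alkene carbon (C2) of the coordinated enol ether, and C–C reductive elimination from the seven-membered acyl alkyl rhodacycle forms C3–C4 and returns the catalyst. The closest known reaction types are the rhodium bisphosphine catalysed enantioselective intramolecular hydroacylation of 1,1-disubstituted alkenes (2-allylbenzaldehydes to 3-substituted tetralones, N-vinylindole-2-carbaldehydes to fused ketones) and the phenoxide-chelation-assisted hydroacylations of salicylaldehydes; an aryl 1-arylvinyl ether closing to a chroman-4-one has not been shown. Ring C closes in a formal 6-endo-trig mode, the acyl carbon bonding to the terminal alkene carbon. C2 is set in the hydride insertion, where the axially chiral bisphosphine on rhodium chooses the enol ether face (catalyst control, no other stereocentre present). The step needs regioselectivity for the six-membered ketone over a 2-methylbenzofuran-3-one with a quaternary carbon, which the 1,1-disubstitution should secure because rhodium avoids the fully substituted carbon, and chemoselectivity over the prenyl alkene, which is trisubstituted and meta to the formyl group and so cannot reach the acyl rhodium centre. The aprotic, slightly basic medium should protect the acid-labile enol ether until it has cyclized.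

Step 8
Reactants: 10 (2S)-5-hydroxy-7-methoxy-6-(3-methylbut-2-en-1-yl)-2-{4-[tri(propan-2-yl)silyloxy]phenyl}-2,3-dihydro-4H-chromen-4-one
Product: 11 target
Conditions: TBAF (1.1 equiv), AcOH (1.2 equiv), THF, 0 °C
Reagents that add atoms: none
Why: Fluoride-mediated desilylation of the aryl silyl ether, buffered with acetic acid so that the base-sensitive flavanone should neither open to the chalcone nor racemize at C2, with the prenyl group and the chelated C5 hydroxyl unaffected.

**Compound list**

1 | 2,4,6-trihydroxybenzaldehyde | O=Cc1c(O)cc(O)cc1O | starting material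
2 | 2,6-dihydroxy-4-methoxybenzaldehyde | COc1cc(O)c(C=O)c(O)c1 | intermediate
3 | prenyl bromide (1-bromo-3-methylbut-2-ene) | CC(C)=CCBr | starting material
4 | 2,6-dihydroxy-4-methoxy-3-(3-methylbut-2-en-1-yl)benzaldehyde | COc1cc(O)c(C=O)c(O)c1CC=C(C)C | intermediate
5 | 2-bromo-1-(4-hydroxyphenyl)ethan-1-one | O=C(CBr)c1ccc(O)cc1 | starting material
6 | 2-bromo-1-{4-[tri(propan-2-yl)silyloxy]phenyl}ethan-1-one | O=C(CBr)c1ccc(O[Si](C(C)C)(C(C)C)C(C)C)cc1 | intermediate
7 | rac-2-bromo-1-{4-[tri(propan-2-yl)silyloxy]phenyl}ethan-1-ol | OC(CBr)c1ccc(O[Si](C(C)C)(C(C)C)C(C)C)cc1 | intermediate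
8 | rac-6-(2-bromo-1-{4-[tri(propan-2-yl)silyloxy]phenyl}ethoxy)-2-hydroxy-4-methoxy-3-(3-methylbut-2-en-1-yl)benzaldehyde | COc1cc(OC(CBr)c2ccc(O[Si](C(C)C)(C(C)C)C(C)C)cc2)c(C=O)c(O)c1CC=C(C)C | intermediate
9 | 2-hydroxy-4-methoxy-3-(3-methylbut-2-en-1-yl)-6-[(1-{4-[tri(propan-2-yl)silyloxy]phenyl}ethenyl)oxy]benzaldehyde | COc1cc(OC(=C)c2ccc(O[Si](C(C)C)(C(C)C)C(C)C)cc2)c(C=O)c(O)c1CC=C(C)C | intermediate
10 | (2S)-5-hydroxy-7-methoxy-6-(3-methylbut-2-en-1-yl)-2-{4-[tri(propan-2-yl)silyloxy]phenyl}-2,3-dihydro-4H-chromen-4-one | COc1cc2c(c(O)c1CC=C(C)C)C(=O)C[C@@H](c1ccc(O[Si](C(C)C)(C(C)C)C(C)C)cc1)O2 | intermediate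
11 | (2S)-5-hydroxy-2-(4-hydroxyphenyl)-7-methoxy-6-(3-methylbut-2-en-1-yl)-2,3-dihydro-4H-chromen-4-one | COc1cc2c(c(O)c1CC=C(C)C)C(=O)C[C@@H](c1ccc(O)cc1)O2 | target

**Step count and risks**

Total step count: 8. Longest linear sequence: 6 steps (steps 1, 2, 5, 6, 7, 8).

Steps most likely to fail:

1. Step 7 (proposed new method). The acyl rhodium hydride may decarbonylate before the hindered enol ether inserts. The hydride may be delivered to the terminal carbon, leading to five-membered ring closure. Facial discrimination of the enol ether may be poor. Adventitious acid may hydrolyse the enol ether. The fallback uses known chemistry, sets out from 6 and 4 and returns at 10. Corey–Bakshi–Shibata reduction of 6 ((S)-2-methyl-CBS-oxazaborolidine, BH3·SMe2, THF) should give (S)-2-bromo-1-{4-[tri(propan-2-yl)silyloxy]phenyl}ethan-1-ol F1. Mitsunobu etherification of 4 with this alcohol (PPh3, DIAD) should proceed with inversion to (R)-6-(2-bromo-1-{4-[tri(propan-2-yl)silyloxy]phenyl}ethoxy)-2-hydroxy-4-methoxy-3-(3-methylbut-2-en-1-yl)benzaldehyde F2. An N-heterocyclic carbene (3-benzyl-5-(2-hydroxyethyl)-4-methylthiazolium chloride, Cs2CO3, dioxane) then adds to the formyl group, and the Breslow intermediate displaces the primary bromide in an intramolecular SN2 reaction. This forms the same C3–C4 bond and releases 10 with the preset stereocentre untouched; it is the known umpolung alkylation of 2-(2-haloethoxy)benzaldehydes to chroman-4-ones. The base exposure would be kept short to limit ring opening of 10.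

2. Step 2. O-prenylation, a second C-prenylation at C5 and hydrolysis of the allylic bromide may compete with the desired C-alkylation. The fallback sets out from 2 and returns at 4. O-Alkylation of one of the two equivalent hydroxyls with tert-butyl 2-methylbut-3-en-2-yl carbonate and Pd(PPh3)4 (zerovalent palladium, THF) should give 2-hydroxy-4-methoxy-6-[(2-methylbut-3-en-2-yl)oxy]benzaldehyde F3. Aromatic Claisen rearrangement on heating (N,N-diethylaniline, about 120 °C) then transfers the allyl unit, as a normal prenyl group, to the only free ortho carbon and gives 4 with unambiguous regiochemistry.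

3. Step 5. Etherification may occur at the prenyl-flanked hydroxyl (which would lead to the 8-prenyl series), double alkylation may occur, or the activated benzylic alcohol may ionize or eliminate. The fallback sets out from 2 and 7 and returns at 8, bypassing step 2. Mitsunobu etherification of symmetric 2 with 7 raises no regiochemical question and should give rac-2-(2-bromo-1-{4-[tri(propan-2-yl)silyloxy]phenyl}ethoxy)-6-hydroxy-4-methoxybenzaldehyde F4. Palladium-catalysed O-alkylation of the remaining hydroxyl with tert-butyl 2-methylbut-3-en-2-yl carbonate (Pd(PPh3)4) should give rac-2-(2-bromo-1-{4-[tri(propan-2-yl)silyloxy]phenyl}ethoxy)-4-methoxy-6-[(2-methylbut-3-en-2-yl)oxy]benzaldehyde F5. Thermal Claisen rearrangement then places the prenyl group on the single open carbon ortho to that oxygen, giving 8 with the hydroxyl and prenyl group correctly adjacent.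

**Further compounds**

F1 | step 7 | (S)-2-bromo-1-{4-[tri(propan-2-yl)silyloxy]phenyl}ethan-1-ol | O[C@H](CBr)c1ccc(O[Si](C(C)C)(C(C)C)C(C)C)cc1
F2 | step 7 | (R)-6-(2-bromo-1-{4-[tri(propan-2-yl)silyloxy]phenyl}ethoxy)-2-hydroxy-4-methoxy-3-(3-methylbut-2-en-1-yl)benzaldehyde | COc1cc(O[C@@H](CBr)c2ccc(O[Si](C(C)C)(C(C)C)C(C)C)cc2)c(C=O)c(O)c1CC=C(C)C
F3 | step 2 | 2-hydroxy-4-methoxy-6-[(2-methylbut-3-en-2-yl)oxy]benzaldehyde | COc1cc(O)c(C=O)c(OC(C)(C)C=C)c1
F4 | step 5 | rac-2-(2-bromo-1-{4-[tri(propan-2-yl)silyloxy]phenyl}ethoxy)-6-hydroxy-4-methoxybenzaldehyde | COc1cc(O)c(C=O)c(OC(CBr)c2ccc(O[Si](C(C)C)(C(C)C)C(C)C)cc2)c1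
F5 | step 5 | rac-2-(2-bromo-1-{4-[tri(propan-2-yl)silyloxy]phenyl}ethoxy)-4-methoxy-6-[(2-methylbut-3-en-2-yl)oxy]benzaldehyde | COc1cc(OC(C)(C)C=C)c(C=O)c(OC(CBr)c2ccc(O[Si](C(C)C)(C(C)C)C(C)C)cc2)c1
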